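**Retrosynthetic overview**
- The target comes from acid deprotection of a ketal / silyl ether / tert‑butyl ester precursor. The ring–heptenyl bond is cut by Suzuki–Miyaura coupling of a ring vinyl bromide with potassium (E)‑hept‑1‑enyltrifluoroborate (from 1‑heptyne).
- The cis‑epoxy alcohol comes from face‑selective reduction of an epoxy ketone. The oxirane comes from a catalytic enantioselective nucleophilic epoxidation of a p‑quinone monoketal, which sets both oxirane stereocentres.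
- The monoketal comes from oxidative dearomatisation of a 2,3,5‑trisubstituted phenol built on 3‑bromophenol.
- The phenol comes from Pd‑catalysed allyl–aryl coupling of an aryl boronate (ortho‑lithiation/formylation, then Ir‑catalysed meta C–H borylation) with tert‑butyl (E)‑4‑bromo‑2‑methylbut‑2‑enoate (Wittig, from 2‑bromopropanoyl bromide and glycolaldehyde dimer).
- Ring order: the six‑membered carbocycle is present from the start as the arene and is dearomatised late; the oxirane is formed last.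

Assumption: the target is taken exactly as drawn, i.e. (1S,5S,6S) with the hydroxyl and the oxirane oxygen on the same ring face and both side‑chain alkenes E; operations run through without isolation count as one step; bicyclic compounds are numbered as 7‑oxabicyclo[4.1.0]heptenes (C1 = oxirane carbon bearing the butenoate chain, C2 = ketal or ketone carbon, C3 = C–Br or C–heptenyl, C4 = C–CH2O, C5 = C=O or CHOH, C6 = oxirane CH).

**Fragment A: aryl boronate**

Step 1
Reactants: 1 (3‑bromophenol)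
Product: 2 THP ether 2‑(3‑bromophenoxy)oxane (racemic at the acetal carbon)
Conditions: 3,4‑dihydro‑2H‑pyran (1.5 equiv), pyridinium p‑toluenesulfonate (PPTS, 5 mol %), CH2Cl2, rt
Reagents that add atoms: 3,4‑dihydro‑2H‑pyran, C1=COCCC1
Why: Acid‑catalysed addition of the phenol to the enol ether (tetrahydropyranylation) gives a base‑stable acetal that directs the next metalation and can later be removed without touching a silyl ether.

Step 2
Reactants: 2 (THP ether)
Product: 5 benzylic alcohol [2‑bromo‑6‑(oxan‑2‑yloxy)phenyl]methanol, via aryllithium 3 (not isolated), via aldehyde 4 (not isolated)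
Conditions: LiN(iPr)2 (1.1 equiv), THF, −78 °C, 1 h; DMF (1.5 equiv), −78 → 0 °C; then MeOH, NaBH4 (1.0 equiv), 0 °C
Reagents that add atoms: N,N‑dimethylformamide, CN(C)C=O
Why: Directed ortho‑metalation removes the C–H flanked by the acetal oxygen and bromine (the most acidic one; the amide base gives no Br/Li exchange and −78 °C suppresses aryne formation), DMF formylates the aryllithium and borohydride reduces the aldehyde in the same flask.

Step 3
Reactants: 5 (benzylic alcohol)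
Product: 6 silyl ether {[2‑bromo‑6‑(oxan‑2‑yloxy)phenyl]methoxy}(tert‑butyl)dimethylsilane
Conditions: TBSCl (1.2 equiv), imidazole (2.5 equiv), DMF, rt
Reagents that add atoms: tert‑butyldimethylsilyl chloride, CC(C)(C)[Si](C)(C)Cl
Why: Standard imidazole‑promoted silylation of a primary alcohol; a silyl ether is a poor leaving group, which later keeps the CH2O arm inert toward the peroxide nucleophile.

Step 4
Reactants: 6 (silyl ether)
Product: 7 aryl boronate 2‑[3‑bromo‑4‑({[tert‑butyl(dimethyl)silyl]oxy}methyl)‑5‑(oxan‑2‑yloxy)phenyl]‑4,4,5,5‑tetramethyl‑1,3,2‑dioxaborolane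
Conditions: [Ir(OMe)(cod)]2 (1.5 mol %), 4,4′‑di‑tert‑butyl‑2,2′‑bipyridine (3 mol %), B2pin2 (1.0 equiv), THF, 80 °C
Reagents that add atoms: bis(pinacolato)diboron, CC1(C)OB(OC1(C)C)B1OC(C)(C)C(C)(C)O1
Why: Iridium‑catalysed aromatic C–H borylation is sterically controlled, so of the three ring C–H bonds only the one with no ortho substituent (meta to Br and to O, para to CH2OSi) reacts; aryl bromides, acetals and silyl ethers are tolerated.

**Fragment B: allylic bromide**

Step 5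
Reactants: 8 (2‑bromopropanoyl bromide, racemic)
Product: 9 ester tert‑butyl 2‑bromopropanoate (racemic)
Conditions: t‑BuOH (1.2 equiv), pyridine (1.2 equiv), CH2Cl2, 0 °C → rt
Reagents that add atoms: tert‑butanol, CC(C)(C)O
Why: Acylation of the alcohol by the acid bromide with pyridine as acid scavenger; the tert‑butyl ester survives every basic, reductive and Pd step and leaves by acidolysis at the end.

Step 6
Reactants: 9 (tert‑butyl 2‑bromopropanoate)
Product: 11 ylide tert‑butyl 2‑(triphenyl‑λ5‑phosphanylidene)propanoate, via phosphonium bromide 10 (not isolated)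
Conditions: PPh3 (1.0 equiv), toluene, 80 °C; then 1 M aq. NaOH, CH2Cl2, rt
Reagents that add atoms: triphenylphosphine, c1ccc(cc1)P(c1ccccc1)c1ccccc1
Why: SN2 quaternisation of the phosphine by the α‑bromo ester and deprotonation of the acidic α‑C–H give the stabilised ylide.

Step 7
Reactants: 11 (ylide); 12 (1,4‑dioxane‑2,5‑diol, glycolaldehyde dimer, 0.55 equiv)
Product: 13 allylic alcohol tert‑butyl (E)‑4‑hydroxy‑2‑methylbut‑2‑enoate
Conditions: CH2Cl2, reflux, 12 h
Reagents that add atoms: none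
Why: Wittig olefination of glycolaldehyde (released from its dimer on warming) with an α‑methyl stabilised ylide gives the trisubstituted enoate with E geometry under thermodynamic control of the oxaphosphetane.

Step 8
Reactants: 13 (allylic alcohol)
Product: 14 allylic bromide tert‑butyl (E)‑4‑bromo‑2‑methylbut‑2‑enoate
Conditions: CBr4 (1.2 equiv), PPh3 (1.25 equiv), CH2Cl2, 0 °C
Reagents that add atoms: carbon tetrabromide, BrC(Br)(Br)Br
Why: Appel bromination of a primary allylic alcohol proceeds by SN2 displacement of the oxyphosphonium, without allylic transposition or loss of alkene geometry.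

**Union and elaboration of the core**

Step 9
Reactants: 7 (aryl boronate); 14 (allylic bromide, 1.3 equiv)
Product: 15 coupled arene tert‑butyl (E)‑4‑[3‑bromo‑4‑({[tert‑butyl(dimethyl)silyl]oxy}methyl)‑5‑(oxan‑2‑yloxy)phenyl]‑2‑methylbut‑2‑enoate
Conditions: Pd(PPh3)4 (3 mol %), K3PO4 (2 equiv), THF/H2O 10:1, 40 °C
Reagents that add atoms: none
Why: Allyl–aryl Suzuki–Miyaura coupling: zerovalent palladium inserts into the allylic C–Br bond far faster than into the hindered, electron‑rich aryl bromide at 40 °C, and after transmetalation the aryl group is delivered to the unsubstituted allyl terminus, giving the linear conjugated E enoate.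

Step 10
Reactants: 15 (coupled arene)
Product: 16 phenol tert‑butyl (E)‑4‑[3‑bromo‑4‑({[tert‑butyl(dimethyl)silyl]oxy}methyl)‑5‑hydroxyphenyl]‑2‑methylbut‑2‑enoate
Conditions: PPTS (10 mol %), EtOH, rt
Reagents that add atoms: none
Why: Aryl THP acetals undergo acid‑catalysed trans‑acetalisation far faster than a primary silyl ether or a tert‑butyl ester is cleaved, so only the phenol is released.

Step 11
Reactants: 16 (phenol)
Product: 18 quinone monoketal tert‑butyl (E)‑4‑[5‑bromo‑4‑({[tert‑butyl(dimethyl)silyl]oxy}methyl)‑6,6‑dimethoxy‑3‑oxocyclohexa‑1,4‑dien‑1‑yl]‑2‑methylbut‑2‑enoate, via 4‑methoxyphenol 17 (not isolated)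
Conditions: PhI(OAc)2 (2.2 equiv), MeOH, 0 °C → rt
Reagents that add atoms: methanol, CO
Why: Hypervalent‑iodine oxidative dearomatisation: the phenoxenium intermediate is trapped by methanol at the free para position, and a second oxidation of the resulting 4‑methoxyphenol gives the 4,4‑dimethoxycyclohexadienone, which differentiates the two future carbonyl positions.

Step 12
Reactants: 18 (quinone monoketal)
Product: 19 epoxy ketone tert‑butyl (E)‑4‑[(1S,6R)‑3‑bromo‑4‑({[tert‑butyl(dimethyl)silyl]oxy}methyl)‑2,2‑dimethoxy‑5‑oxo‑7‑oxabicyclo[4.1.0]hept‑3‑en‑1‑yl]‑2‑methylbut‑2‑enoate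
Conditions: catalyst G (10 mol %; N‑octadecyl‑N′,N″‑bis{(2S)‑1‑phenyl‑3‑[3‑(3,5‑bis(trifluoromethyl)phenyl)ureido]propan‑2‑yl}guanidine, free base), cumene hydroperoxide (1.3 equiv), 4 Å molecular sieves, toluene, −40 °C
Reagents that add atoms: cumene hydroperoxide, CC(C)(OO)c1ccccc1
Why: Proposed new method: an enantioselective Weitz–Scheffer epoxidation of a cross‑conjugated p‑quinone monoketal under hydrogen‑bonding Brønsted‑base catalysis, not yet shown for this substrate class or for making a fully substituted oxirane carbon; the guanidine deprotonates the hydroperoxide to a guanidinium‑bound cumylperoxide while the two ureas hydrogen‑bond the dienone carbonyl, the benzyl walls of the C2‑symmetric catalyst must avoid the bulky CH2OSi/Br arm so that one orientation of the flat dienone is preferred, the peroxide adds on one face to the less hindered β‑carbon (the one carrying the butenoate chain), and the enolate closes onto O–O with loss of cumyl oxide (which deprotonates the next hydroperoxide), fixing C1 and C6 together as the cis‑fused (1S,6R) oxirane; the ester alkene and the tetrasubstituted bromo‑alkene are too unreactive to compete; the closest known reaction types are guanidine–urea‑catalysed epoxidation of chalcones and naphthoquinones and the stoichiometric tartrate‑mediated epoxidation of quinone monoketals; the sense of induction cannot be predicted, so it is checked by anomalous‑dispersion X‑ray analysis of bromide 20 and the antipodal catalyst is used if it is opposite.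

Step 13
Reactants: 19 (epoxy ketone)
Product: 20 cis‑epoxy alcohol tert‑butyl (E)‑4‑[(1S,5S,6S)‑3‑bromo‑4‑({[tert‑butyl(dimethyl)silyl]oxy}methyl)‑5‑hydroxy‑2,2‑dimethoxy‑7‑oxabicyclo[4.1.0]hept‑3‑en‑1‑yl]‑2‑methylbut‑2‑enoate
Conditions: NaBH4 (1.2 equiv), CeCl3·7H2O (1.2 equiv), MeOH, −78 °C
Reagents that add atoms: none
Why: Luche 1,2‑reduction: cerium bridges the carbonyl and oxirane oxygens and hydride attacks C5 from the face opposite the oxirane oxygen, so the new hydroxyl is expected cis to the epoxide (5S), without conjugate reduction or loss of bromide.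

**Fragment C: heptenyl trifluoroborate**

Step 14
Reactants: 21 (hept‑1‑yne)
Product: 22 alkenyl boronate 2‑[(E)‑hept‑1‑en‑1‑yl]‑4,4,5,5‑tetramethyl‑1,3,2‑dioxaborolane
Conditions: pinacolborane (1.2 equiv), Cp2Zr(H)Cl (5 mol %), Et3N (10 mol %), neat, 60 °C
Reagents that add atoms: pinacolborane, CC1(C)OBOC1(C)C
Why: Zirconium‑catalysed hydroboration of a terminal alkyne is a syn, anti‑Markovnikov addition and gives only the (E)‑1‑alkenyl boronate.

Step 15
Reactants: 22 (alkenyl boronate)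
Product: 23 potassium (E)‑hept‑1‑en‑1‑yltrifluoroborate
Conditions: KHF2 (4.5 M aq., 4 equiv), MeOH, rt; recrystallise from acetone/Et2O
Reagents that add atoms: potassium hydrogen difluoride, F.[F-].[K+]
Why: Fluoride exchange at boron gives a crystalline, air‑stable salt of defined stoichiometry that releases the boronic acid slowly under coupling conditions, with alkene geometry retained.

**Final assembly**

Step 16
Reactants: 20 (cis‑epoxy alcohol); 23 (trifluoroborate, 1.5 equiv)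
Product: 25 diene tert‑butyl (E)‑4‑[(1S,5S,6S)‑4‑({[tert‑butyl(dimethyl)silyl]oxy}methyl)‑3‑[(E)‑hept‑1‑en‑1‑yl]‑5‑hydroxy‑2,2‑dimethoxy‑7‑oxabicyclo[4.1.0]hept‑3‑en‑1‑yl]‑2‑methylbut‑2‑enoate, via boronic acid 24 (not isolated)
Conditions: PdCl2(dppf)·CH2Cl2 (5 mol %), Cs2CO3 (3 equiv), THF/H2O 10:1, 65 °C
Reagents that add atoms: none
Why: Suzuki–Miyaura coupling of the ring vinyl bromide with the alkenylboron species proceeds with retention at both sp2 carbons; at the ketal stage the substrate has no enone, and the cis‑epoxy alcohol cannot undergo Payne rearrangement, so it tolerates aqueous carbonate.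

Step 17
Reactants: 25 (diene)
Product: 27 target (E)‑4‑[(1S,5S,6S)‑3‑[(E)‑hept‑1‑en‑1‑yl]‑5‑hydroxy‑4‑(hydroxymethyl)‑2‑oxo‑7‑oxabicyclo[4.1.0]hept‑3‑en‑1‑yl]‑2‑methylbut‑2‑enoic acid, via keto diol ester 26 (not isolated)
Conditions: 48 % aq. HF/MeCN 1:9, 0 °C → rt; evaporate; then TFA/CH2Cl2 1:4, 0 °C → rt
Reagents that add atoms: water, O
Why: Aqueous HF hydrolyses the dimethyl ketal and cleaves the silyl ether; once the enone is unmasked the α‑keto oxirane and the γ‑hydroxy enone resist acid ionisation, so acidolysis of the tert‑butyl ester (loss of isobutene) releases the acid without touching a stereocentre.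

**Compound list**
1 | 3‑bromophenol | Oc1cccc(Br)c1 | starting material
2 | 2‑(3‑bromophenoxy)oxane (racemic at the acetal carbon) | Brc1cccc(OC2CCCCO2)c1 | intermediate
3 | [2‑bromo‑6‑(oxan‑2‑yloxy)phenyl]lithium | [Li]c1c(Br)cccc1OC1CCCCO1 | intermediate
4 | 2‑bromo‑6‑(oxan‑2‑yloxy)benzaldehyde | O=Cc1c(Br)cccc1OC1CCCCO1 | intermediate
5 | [2‑bromo‑6‑(oxan‑2‑yloxy)phenyl]methanol | OCc1c(Br)cccc1OC1CCCCO1 | intermediate
6 | {[2‑bromo‑6‑(oxan‑2‑yloxy)phenyl]methoxy}(tert‑butyl)dimethylsilane | CC(C)(C)[Si](C)(C)OCc1c(Br)cccc1OC1CCCCO1 | intermediate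
7 | 2‑[3‑bromo‑4‑({[tert‑butyl(dimethyl)silyl]oxy}methyl)‑5‑(oxan‑2‑yloxy)phenyl]‑4,4,5,5‑tetramethyl‑1,3,2‑dioxaborolane | CC(C)(C)[Si](C)(C)OCc1c(Br)cc(B2OC(C)(C)C(C)(C)O2)cc1OC1CCCCO1 | intermediate
8 | 2‑bromopropanoyl bromide (racemic) | CC(Br)C(=O)Br | starting material
9 | tert‑butyl 2‑bromopropanoate (racemic) | CC(Br)C(=O)OC(C)(C)C | intermediate
10 | [1‑(tert‑butoxy)‑1‑oxopropan‑2‑yl]triphenylphosphonium bromide | CC(C(=O)OC(C)(C)C)[P+](c1ccccc1)(c1ccccc1)c1ccccc1.[Br-] | intermediate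
11 | tert‑butyl 2‑(triphenyl‑λ5‑phosphanylidene)propanoate | CC(C(=O)OC(C)(C)C)=P(c1ccccc1)(c1ccccc1)c1ccccc1 | intermediate
12 | 1,4‑dioxane‑2,5‑diol (glycolaldehyde dimer) | OC1COC(O)CO1 | starting material
13 | tert‑butyl (E)‑4‑hydroxy‑2‑methylbut‑2‑enoate | OC/C=C(\C)C(=O)OC(C)(C)C | intermediate
14 | tert‑butyl (E)‑4‑bromo‑2‑methylbut‑2‑enoate | BrC/C=C(\C)C(=O)OC(C)(C)C | intermediate
15 | tert‑butyl (E)‑4‑[3‑bromo‑4‑({[tert‑butyl(dimethyl)silyl]oxy}methyl)‑5‑(oxan‑2‑yloxy)phenyl]‑2‑methylbut‑2‑enoate | CC(C)(C)[Si](C)(C)OCc1c(Br)cc(C/C=C(\C)C(=O)OC(C)(C)C)cc1OC1CCCCO1 | intermediate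
16 | tert‑butyl (E)‑4‑[3‑bromo‑4‑({[tert‑butyl(dimethyl)silyl]oxy}methyl)‑5‑hydroxyphenyl]‑2‑methylbut‑2‑enoate | CC(C)(C)[Si](C)(C)OCc1c(Br)cc(C/C=C(\C)C(=O)OC(C)(C)C)cc1O | intermediate
17 | tert‑butyl (E)‑4‑[3‑bromo‑4‑({[tert‑butyl(dimethyl)silyl]oxy}methyl)‑5‑hydroxy‑2‑methoxyphenyl]‑2‑methylbut‑2‑enoate | CC(C)(C)[Si](C)(C)OCc1c(Br)c(OC)c(C/C=C(\C)C(=O)OC(C)(C)C)cc1O | intermediate
18 | tert‑butyl (E)‑4‑[5‑bromo‑4‑({[tert‑butyl(dimethyl)silyl]oxy}methyl)‑6,6‑dimethoxy‑3‑oxocyclohexa‑1,4‑dien‑1‑yl]‑2‑methylbut‑2‑enoate | BrC1=C(CO[Si](C)(C)C(C)(C)C)C(=O)C=C(C/C=C(\C)C(=O)OC(C)(C)C)C1(OC)OC | intermediate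
19 | tert‑butyl (E)‑4‑[(1S,6R)‑3‑bromo‑4‑({[tert‑butyl(dimethyl)silyl]oxy}methyl)‑2,2‑dimethoxy‑5‑oxo‑7‑oxabicyclo[4.1.0]hept‑3‑en‑1‑yl]‑2‑methylbut‑2‑enoate | BrC1=C(CO[Si](C)(C)C(C)(C)C)C(=O)[C@@H]2O[C@]2(C/C=C(\C)C(=O)OC(C)(C)C)C1(OC)OC | intermediate
20 | tert‑butyl (E)‑4‑[(1S,5S,6S)‑3‑bromo‑4‑({[tert‑butyl(dimethyl)silyl]oxy}methyl)‑5‑hydroxy‑2,2‑dimethoxy‑7‑oxabicyclo[4.1.0]hept‑3‑en‑1‑yl]‑2‑methylbut‑2‑enoate (OH cis to the oxirane oxygen) | BrC1=C(CO[Si](C)(C)C(C)(C)C)[C@H](O)[C@@H]2O[C@]2(C/C=C(\C)C(=O)OC(C)(C)C)C1(OC)OC | intermediate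
21 | hept‑1‑yne | CCCCCC#C | starting material
22 | 2‑[(E)‑hept‑1‑en‑1‑yl]‑4,4,5,5‑tetramethyl‑1,3,2‑dioxaborolane | CCCCC/C=C/B1OC(C)(C)C(C)(C)O1 | intermediate
23 | potassium (E)‑hept‑1‑en‑1‑yltrifluoroborate | CCCCC/C=C/[B-](F)(F)F.[K+] | intermediate
24 | (E)‑hept‑1‑en‑1‑ylboronic acid | CCCCC/C=C/B(O)O | intermediate
25 | tert‑butyl (E)‑4‑[(1S,5S,6S)‑4‑({[tert‑butyl(dimethyl)silyl]oxy}methyl)‑3‑[(E)‑hept‑1‑en‑1‑yl]‑5‑hydroxy‑2,2‑dimethoxy‑7‑oxabicyclo[4.1.0]hept‑3‑en‑1‑yl]‑2‑methylbut‑2‑enoate | CCCCC/C=C/C1=C(CO[Si](C)(C)C(C)(C)C)[C@H](O)[C@@H]2O[C@]2(C/C=C(\C)C(=O)OC(C)(C)C)C1(OC)OC | intermediate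
26 | tert‑butyl (E)‑4‑[(1S,5S,6S)‑3‑[(E)‑hept‑1‑en‑1‑yl]‑5‑hydroxy‑4‑(hydroxymethyl)‑2‑oxo‑7‑oxabicyclo[4.1.0]hept‑3‑en‑1‑yl]‑2‑methylbut‑2‑enoate | CCCCC/C=C/C1=C(CO)[C@H](O)[C@@H]2O[C@]2(C/C=C(\C)C(=O)OC(C)(C)C)C1=O | intermediate
27 | (E)‑4‑[(1S,5S,6S)‑3‑[(E)‑hept‑1‑en‑1‑yl]‑5‑hydroxy‑4‑(hydroxymethyl)‑2‑oxo‑7‑oxabicyclo[4.1.0]hept‑3‑en‑1‑yl]‑2‑methylbut‑2‑enoic acid | CCCCC/C=C/C1=C(CO)[C@H](O)[C@@H]2O[C@]2(C/C=C(\C)C(=O)O)C1=O | target

**Step count**
- Total: 17 steps.
- Longest linear sequence: 11 steps (1 → 2 → 5 → 6 → 7 → 15 → 16 → 18 → 19 → 20 → 25 → 27; the chain from 8 through 9, 11, 13, 14 is equally long). The heptenyl branch (21 → 22 → 23) has 2 steps before it joins.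

**Three steps most likely to fail**

Step 12 (the proposed epoxidation). Enantioselectivity, or turnover on a β,β‑disubstituted dienone, may be insufficient. The fallback sets out from 18 and comes back at 19. It replaces catalyst control by the known stoichiometric tartrate‑mediated nucleophilic epoxidation of quinone monoketals: Ph3COOH, NaN(SiMe3)2, diisopropyl tartrate, 4 Å molecular sieves, toluene, −55 °C. The L‑(+)‑ and D‑(−)‑tartrates give opposite enantiomers, and the one that delivers (1S,6R)‑19 is kept. This fallback makes no new compound (F0).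

Step 13 (reduction). The facial selectivity may be low or reversed. The fallback sets out from 19 and comes back at 20. Oxirane‑directed hydride delivery with iBu2AlH (THF, −78 °C) gives the C5 epimer, tert‑butyl (E)‑4‑[(1S,5R,6S)‑3‑bromo‑4‑({[tert‑butyl(dimethyl)silyl]oxy}methyl)‑5‑hydroxy‑2,2‑dimethoxy‑7‑oxabicyclo[4.1.0]hept‑3‑en‑1‑yl]‑2‑methylbut‑2‑enoate F3 (the same epimer is obtained if the Luche reduction goes the wrong way). Mitsunobu inversion (4‑nitrobenzoic acid, PPh3, diisopropyl azodicarboxylate, toluene, 0 °C → rt) gives the (5S) ester tert‑butyl (E)‑4‑[(1S,5S,6S)‑3‑bromo‑4‑({[tert‑butyl(dimethyl)silyl]oxy}methyl)‑2,2‑dimethoxy‑5‑[(4‑nitrobenzoyl)oxy]‑7‑oxabicyclo[4.1.0]hept‑3‑en‑1‑yl]‑2‑methylbut‑2‑enoate F4. Methanolysis (K2CO3, MeOH, 0 °C) then returns 20.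

Step 9 (allyl–aryl coupling). The boronate also carries an aryl bromide, so oligomers may form, and the arylated enoate may deconjugate toward the styrene. The fallback sets out from 7 and comes back at 15, building the side‑chain alkene by olefination instead. Copper‑catalysed allylation of the boronate (CuCl (10 mol %), 1,3‑bis(2,6‑diisopropylphenyl)imidazolium chloride (10 mol %), KOtBu, allyl bromide, THF, 45 °C; copper does not insert into the aryl bromide) gives {[2‑bromo‑6‑(oxan‑2‑yloxy)‑4‑(prop‑2‑en‑1‑yl)phenyl]methoxy}(tert‑butyl)dimethylsilane F1. Lemieux–Johnson cleavage (OsO4 (2 mol %), NaIO4, 2,6‑lutidine, dioxane/H2O) gives 2‑[3‑bromo‑4‑({[tert‑butyl(dimethyl)silyl]oxy}methyl)‑5‑(oxan‑2‑yloxy)phenyl]acetaldehyde F2. This aldehyde is used at once in an E‑selective Wittig reaction with ylide 11 (CH2Cl2, rt) to give 15.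

Further compounds
F1 | step 9 | {[2‑bromo‑6‑(oxan‑2‑yloxy)‑4‑(prop‑2‑en‑1‑yl)phenyl]methoxy}(tert‑butyl)dimethylsilane | CC(C)(C)[Si](C)(C)OCc1c(Br)cc(CC=C)cc1OC1CCCCO1
F2 | step 9 | 2‑[3‑bromo‑4‑({[tert‑butyl(dimethyl)silyl]oxy}methyl)‑5‑(oxan‑2‑yloxy)phenyl]acetaldehyde | CC(C)(C)[Si](C)(C)OCc1c(Br)cc(CC=O)cc1OC1CCCCO1
F0 | step 12 | none | none
F3 | step 13 | tert‑butyl (E)‑4‑[(1S,5R,6S)‑3‑bromo‑4‑({[tert‑butyl(dimethyl)silyl]oxy}methyl)‑5‑hydroxy‑2,2‑dimethoxy‑7‑oxabicyclo[4.1.0]hept‑3‑en‑1‑yl]‑2‑methylbut‑2‑enoate | BrC1=C(CO[Si](C)(C)C(C)(C)C)[C@@H](O)[C@@H]2O[C@]2(C/C=C(\C)C(=O)OC(C)(C)C)C1(OC)OC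
F4 | step 13 | tert‑butyl (E)‑4‑[(1S,5S,6S)‑3‑bromo‑4‑({[tert‑butyl(dimethyl)silyl]oxy}methyl)‑2,2‑dimethoxy‑5‑[(4‑nitrobenzoyl)oxy]‑7‑oxabicyclo[4.1.0]hept‑3‑en‑1‑yl]‑2‑methylbut‑2‑enoate | BrC1=C(CO[Si](C)(C)C(C)(C)C)[C@H](OC(=O)c3ccc(cc3)[N+](=O)[O-])[C@@H]2O[C@]2(C/C=C(\C)C(=O)OC(C)(C)C)C1(OC)OC
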